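**Plan**
- Retrosynthesis: remove the four O-benzyl groups and the O-methyl group on C8. Then cut O1–C8a of the pyranone (ring C), then C2–C3 of the open 1,3-diketone, then the C4–C4a aryl–carbonyl bond.
- Enabling feature: the oxygens on C5 and C8 of ring A are para to each other, so ring A is a latent 1,4-benzoquinone. In that quinone the ring CH next to C4a (future C8a) is an acceptor carbon and can take up the enol oxygen O1.
- Forward: rings A and B are bought as arenes. Ring A is oxygenated, benzylated, brominated and acylated (ArLi + Weinreb amide) to an α-benzyloxy ketone. C-aroylation with the ring-B acid chloride completes the C4–C3–C2 chain.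
- Ring C is the only ring built. Ce(IV) converts ring A into the acylquinone and the diketone enol closes O1–C8a. 8-O-Methylation beside the chelated 5-OH and global hydrogenolysis finish the route.
- Stereochemistry: the target has none. The one sp3 centre on the way (C3 of the diketone) is racemic, enolisable and becomes sp2 on ring closure.

Key step: step 10

Remark: the target SMILES contains no stereocentre, stereogenic axis or configurable double bond, so the compound is achiral and no enantiomer has to be selected.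

**Step 1**
Reactants: 1 2,5-dimethoxybenzaldehyde
Product: 3 2,5-dimethoxyphenol, via aryl formate 2 (not isolated)
Conditions: mCPBA, CH2Cl2, 0 °C → rt; then K2CO3 (cat.), MeOH, rt
Reagents that add atoms: mCPBA (3-chloroperoxybenzoic acid), O=C(OO)c1cccc(Cl)c1
Why: Baeyer–Villiger oxidation of an electron-rich benzaldehyde proceeds with aryl migration (Dakin-type outcome) to the aryl formate, which base-catalysed methanolysis should cleave to the phenol.

**Step 2**
Reactants: 3 2,5-dimethoxyphenol
Product: 4 2-(benzyloxy)-1,4-dimethoxybenzene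
Conditions: BnBr, K2CO3, DMF, rt
Reagents that add atoms: benzyl bromide, BrCc1ccccc1
Why: Williamson ether synthesis of a phenoxide with a reactive benzylic halide, with no competing nucleophile in 3.

**Step 3**
Reactants: 4 2-(benzyloxy)-1,4-dimethoxybenzene
Product: 5 1-(benzyloxy)-4-bromo-2,5-dimethoxybenzene
Conditions: NBS (1.0 equiv), MeCN, 0 °C
Reagents that add atoms: N-bromosuccinimide, O=C1CCC(=O)N1Br
Why: Electrophilic aromatic bromination should go to the one ring CH that is para to OBn and ortho to OMe, the usual site of attack on 1,2,4-trialkoxybenzenes, and the polar NBS/MeCN conditions spare the benzylic CH2.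

**Step 4**
Reactants: 6 benzyloxyacetyl chloride
Product: 7 2-(benzyloxy)-N-methoxy-N-methylacetamide
Conditions: MeNHOMe·HCl, K2CO3, CH2Cl2–H2O, 0 °C
Reagents that add atoms: N,O-dimethylhydroxylamine hydrochloride, CNOC.Cl
Why: Schotten–Baumann N-acylation of the hydroxylamine is faster than hydrolysis of the acid chloride and should give the Weinreb amide cleanly.

**Step 5**
Reactants: 5 1-(benzyloxy)-4-bromo-2,5-dimethoxybenzene; 7 2-(benzyloxy)-N-methoxy-N-methylacetamide
Product: 9 2-(benzyloxy)-1-[4-(benzyloxy)-2,5-dimethoxyphenyl]ethan-1-one, via aryllithium 8 (not isolated)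
Conditions: n-BuLi, THF, −78 °C; then 7, −78 °C → 0 °C; aq NH4Cl
Reagents that add atoms: none
Why: Bromine–lithium exchange followed by the Weinreb ketone synthesis stops at the chelated tetrahedral adduct, and it is preferred to a Friedel–Crafts acylation because Lewis acids strip benzyl ethers and decarbonylate α-alkoxyacyl chlorides.

**Step 6**
Reactants: 10 3,5-dihydroxy-4-methoxybenzoic acid (4-O-methylgallic acid)
Product: 11 benzyl 3,5-bis(benzyloxy)-4-methoxybenzoate
Conditions: BnBr (3.3 equiv), K2CO3, DMF, 60 °C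
Reagents that add atoms: benzyl bromide, BrCc1ccccc1
Why: Williamson O-alkylation of both phenoxides and of the carboxylate in one operation avoids any need to tell the three acidic sites apart.

**Step 7**
Reactants: 11 benzyl 3,5-bis(benzyloxy)-4-methoxybenzoate
Product: 12 3,5-bis(benzyloxy)-4-methoxybenzoic acid
Conditions: KOH, THF–MeOH–H2O, 50 °C; then aq HCl
Reagents that add atoms: potassium hydroxide, [K+].[OH-]
Why: Saponification by acyl–oxygen cleavage removes only the ester benzyl group, since aryl benzyl and methyl ethers are inert to hydroxide.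

**Step 8**
Reactants: 12 3,5-bis(benzyloxy)-4-methoxybenzoic acid
Product: 13 3,5-bis(benzyloxy)-4-methoxybenzoyl chloride
Conditions: (COCl)2, DMF (cat.), CH2Cl2, 0 °C → rt
Reagents that add atoms: oxalyl chloride, O=C(Cl)C(=O)Cl
Why: Acid chloride formation under Vilsmeier-type DMF catalysis runs cold and gives only gaseous by-products, so the ethers are not at risk.

**Step 9**
Reactants: 9 2-(benzyloxy)-1-[4-(benzyloxy)-2,5-dimethoxyphenyl]ethan-1-one; 13 3,5-bis(benzyloxy)-4-methoxybenzoyl chloride
Product: 15 2-(benzyloxy)-1-[4-(benzyloxy)-2,5-dimethoxyphenyl]-3-[3,5-bis(benzyloxy)-4-methoxyphenyl]propane-1,3-dione (racemic, enolisable), via lithium enolate 14 (not isolated)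
Conditions: LiHMDS (2.1 equiv), THF, −78 °C; then 13, −78 °C → 0 °C; aq NH4Cl
Reagents that add atoms: none
Why: Claisen-type C-acylation of a preformed chelated lithium enolate with an aroyl chloride, in which the second equivalent of base deprotonates the more acidic diketone as it forms and so suppresses proton exchange and double acylation.

**Step 10**
Reactants: 15 2-(benzyloxy)-1-[4-(benzyloxy)-2,5-dimethoxyphenyl]-3-[3,5-bis(benzyloxy)-4-methoxyphenyl]propane-1,3-dione
Product: 18 3,7-bis(benzyloxy)-2-[3,5-bis(benzyloxy)-4-methoxyphenyl]-5,8-dihydroxy-4H-chromen-4-one, via acylquinone 16 (not isolated), via chromenetrione 17 (not isolated)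
Conditions: CAN (4.5 equiv), MeCN–H2O (3:1), 0 °C → rt, short contact time; then aq Na2S2O4, EtOAc, rt
Reagents that add atoms: water, O
Why: Proposed new method: Ce(IV) removes two electrons from the 1,2,4-trialkoxy ring, the most easily oxidised arene in 15, and water displaces the two para methoxy groups to give 2-acyl-5-benzyloxy-1,4-benzoquinone 16, in which the ring CH next to the acyl-bearing carbon (future C8a) is the acceptor terminus of two enone systems at once, C5=O/C4a=C8a and C4=O/C4a=C8a. The Z-enol with its hydroxyl on the ring-B carbon (C2) then adds through oxygen to that CH in a 6-endo-trig oxa-Michael closure that forms O1–C8a, and tautomerisation to the aromatic quinol makes the closure irreversible; no stereocentre is created and C3 becomes sp2. The surplus Ce(IV) carries the quinol on to chromene-4,5,8-trione 17, so that unreacted 16 is never used up as the oxidant of its own product, and dithionite returns 17 to 18 in the work-up. The closest known reaction types are Ce(IV) oxidative demethylation of 2,5-dimethoxyaryl ketones, C3-selective conjugate addition of heteronucleophiles to 2-acylquinones, and phenol-to-quinone oxa-Michael closures that give xanthones; the enol oxygen of a 1,3-diketone has not been shown to build a chromone in this way. The step needs O-attack at C8a and nowhere else, and the substrate secures this because C6=C7 carries the benzyloxy donor and lies beyond the reach of the tether, hemiketal formation at the C5 carbonyl is reversible, and attack through carbon C3 would require a four-membered ring.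

**Step 11**
Reactants: 18 3,7-bis(benzyloxy)-2-[3,5-bis(benzyloxy)-4-methoxyphenyl]-5,8-dihydroxy-4H-chromen-4-one
Product: 19 3,7-bis(benzyloxy)-2-[3,5-bis(benzyloxy)-4-methoxyphenyl]-5-hydroxy-8-methoxy-4H-chromen-4-one
Conditions: MeI (1.1 equiv), K2CO3 (1.2 equiv), degassed acetone, Ar, rt → 40 °C
Reagents that add atoms: iodomethane, CI
Why: Williamson methylation under chelation control, the standard partial methylation of 5,8-dihydroxyflavones, should alkylate only 8-OH because 5-OH is held in a hydrogen bond to C4=O and is much less acidic and nucleophilic.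

**Step 12**
Reactants: 19 3,7-bis(benzyloxy)-2-[3,5-bis(benzyloxy)-4-methoxyphenyl]-5-hydroxy-8-methoxy-4H-chromen-4-one
Product: 20 2-(3,5-dihydroxy-4-methoxyphenyl)-3,5,7-trihydroxy-8-methoxy-4H-chromen-4-one (CNP0103387.0)
Conditions: H2 (1 atm), 10% Pd/C, THF–MeOH, rt
Reagents that add atoms: none
Why: Catalytic hydrogenolysis cleaves all four benzyl ethers, while the methyl ethers and the fully substituted, conjugated C2=C3 bond of the flavonol are inert under these conditions.

**Compound list**
1 | 2,5-dimethoxybenzaldehyde | COc1ccc(OC)c(C=O)c1 | starting material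
2 | 2,5-dimethoxyphenyl formate | COc1ccc(OC)c(OC=O)c1 | intermediate
3 | 2,5-dimethoxyphenol | COc1ccc(OC)c(O)c1 | intermediate
4 | 2-(benzyloxy)-1,4-dimethoxybenzene | COc1ccc(OC)c(OCc2ccccc2)c1 | intermediate
5 | 1-(benzyloxy)-4-bromo-2,5-dimethoxybenzene | COc1cc(Br)c(OC)cc1OCc1ccccc1 | intermediate
6 | benzyloxyacetyl chloride | O=C(Cl)COCc1ccccc1 | starting material
7 | 2-(benzyloxy)-N-methoxy-N-methylacetamide | CON(C)C(=O)COCc1ccccc1 | intermediate
8 | [4-(benzyloxy)-2,5-dimethoxyphenyl]lithium | [Li]c1cc(OC)c(OCc2ccccc2)cc1OC | intermediate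
9 | 2-(benzyloxy)-1-[4-(benzyloxy)-2,5-dimethoxyphenyl]ethan-1-one | COc1cc(C(=O)COCc2ccccc2)c(OC)cc1OCc1ccccc1 | intermediate
10 | 3,5-dihydroxy-4-methoxybenzoic acid (4-O-methylgallic acid) | COc1c(O)cc(C(=O)O)cc1O | starting material
11 | benzyl 3,5-bis(benzyloxy)-4-methoxybenzoate | COc1c(OCc2ccccc2)cc(C(=O)OCc2ccccc2)cc1OCc1ccccc1 | intermediate
12 | 3,5-bis(benzyloxy)-4-methoxybenzoic acid | COc1c(OCc2ccccc2)cc(C(=O)O)cc1OCc1ccccc1 | intermediate
13 | 3,5-bis(benzyloxy)-4-methoxybenzoyl chloride | COc1c(OCc2ccccc2)cc(C(=O)Cl)cc1OCc1ccccc1 | intermediate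
14 | lithium (Z)-2-(benzyloxy)-1-[4-(benzyloxy)-2,5-dimethoxyphenyl]ethen-1-olate | [Li]O/C(=C\OCc1ccccc1)c1cc(OC)c(OCc2ccccc2)cc1OC | intermediate
15 | 2-(benzyloxy)-1-[4-(benzyloxy)-2,5-dimethoxyphenyl]-3-[3,5-bis(benzyloxy)-4-methoxyphenyl]propane-1,3-dione (racemic) | COc1cc(C(=O)C(OCc2ccccc2)C(=O)c2cc(OCc3ccccc3)c(OC)c(OCc3ccccc3)c2)c(OC)cc1OCc1ccccc1 | intermediate
16 | 2-(benzyloxy)-1-[4-(benzyloxy)-3,6-dioxocyclohexa-1,4-dien-1-yl]-3-[3,5-bis(benzyloxy)-4-methoxyphenyl]propane-1,3-dione (racemic) | O=C1C=C(OCc2ccccc2)C(=O)C=C1C(=O)C(OCc1ccccc1)C(=O)c1cc(OCc2ccccc2)c(OC)c(OCc2ccccc2)c1 | intermediate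
17 | 3,7-bis(benzyloxy)-2-[3,5-bis(benzyloxy)-4-methoxyphenyl]-4H-chromene-4,5,8-trione | COc1c(OCc2ccccc2)cc(C2=C(OCc3ccccc3)C(=O)C3=C(O2)C(=O)C(OCc2ccccc2)=CC3=O)cc1OCc1ccccc1 | intermediate
18 | 3,7-bis(benzyloxy)-2-[3,5-bis(benzyloxy)-4-methoxyphenyl]-5,8-dihydroxy-4H-chromen-4-one | COc1c(OCc2ccccc2)cc(-c2oc3c(O)c(OCc4ccccc4)cc(O)c3c(=O)c2OCc2ccccc2)cc1OCc1ccccc1 | intermediate
19 | 3,7-bis(benzyloxy)-2-[3,5-bis(benzyloxy)-4-methoxyphenyl]-5-hydroxy-8-methoxy-4H-chromen-4-one | COc1c(OCc2ccccc2)cc(-c2oc3c(OC)c(OCc4ccccc4)cc(O)c3c(=O)c2OCc2ccccc2)cc1OCc1ccccc1 | intermediate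
20 | 2-(3,5-dihydroxy-4-methoxyphenyl)-3,5,7-trihydroxy-8-methoxy-4H-chromen-4-one | COc1c(O)cc(-c2oc3c(OC)c(O)cc(O)c3c(=O)c2O)cc1O | target

**Step count**
Total step count: 12.
Longest linear sequence: 8 steps (1, 2, 3, 5, 9, 10, 11, 12).

**Steps most likely to fail**

**Step 10.** Several processes could compete:
- Ce(IV) may take an electron from the diketone enol and oxidise C3 before ring A has reacted.
- Dealkylation may remove the C7 benzyl together with the C8 methyl and lead towards an ortho-quinone.
- Enolisation may be too slow, so that water adds to the acylquinone or hydrolyses the 7-benzyloxy vinylogous ester.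

The fallback uses known chemistry only. It sets out from acid 12 and acid chloride 13 and returns at 18. Hoesch acylation of phloroglucinol with benzyloxyacetonitrile (ZnCl2, HCl, Et2O; then hot water) gives 2-(benzyloxy)-1-(2,4,6-trihydroxyphenyl)ethan-1-one F1. Compounds 12 and 13 are joined (pyridine, CH2Cl2) to 3,5-bis(benzyloxy)-4-methoxybenzoic anhydride F2. Allan–Robinson condensation of F1 with F2 (Et3N, 160 °C; then KOH, EtOH to strip aroyl esters) gives 3-(benzyloxy)-2-[3,5-bis(benzyloxy)-4-methoxyphenyl]-5,7-dihydroxy-4H-chromen-4-one F3. The non-chelated 7-OH is benzylated (BnBr, 1 equiv, K2CO3, acetone) to 3,7-bis(benzyloxy)-2-[3,5-bis(benzyloxy)-4-methoxyphenyl]-5-hydroxy-4H-chromen-4-one F4. Elbs persulfate oxidation (K2S2O8, aq KOH–pyridine, rt) oxygenates C8, para to 5-OH, as potassium 3,7-bis(benzyloxy)-2-[3,5-bis(benzyloxy)-4-methoxyphenyl]-5-hydroxy-4-oxo-4H-chromen-8-yl sulfate F5. Warm aq HCl with Na2SO3 then hydrolyses F5 to 18.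

**Step 9.** The enolate may be acylated on oxygen or twice. The hindered 2-alkoxy diketone may also undergo retro-Claisen cleavage during the quench.

The fallback replaces acylation by aldol addition and oxidation. It sets out from ester 11 and ketone 9 and returns at 15. LiAlH4 (THF, 0 °C) reduces 11 to [3,5-bis(benzyloxy)-4-methoxyphenyl]methanol F6, and MnO2 (CH2Cl2) oxidises this to 3,5-bis(benzyloxy)-4-methoxybenzaldehyde F7. Enolate 14, generated from 9 as before, adds to F7 at −78 °C to give 2-(benzyloxy)-1-[4-(benzyloxy)-2,5-dimethoxyphenyl]-3-[3,5-bis(benzyloxy)-4-methoxyphenyl]-3-hydroxypropan-1-one F8. F8 forms as a mixture of diastereomers, which does not matter here. Dess–Martin oxidation of F8 gives 15.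

**Step 11.** The quinol anion may be re-oxidised by traces of air before it is alkylated. Alkylation may also spill over to the chelated 5-OH.

The fallback methylates both hydroxyls and then takes one methyl off. It sets out from 18 and returns at 19. Exhaustive methylation under reducing phase-transfer conditions (Me2SO4, KOH, Na2S2O4, Bu4NBr, THF–H2O) gives 3,7-bis(benzyloxy)-2-[3,5-bis(benzyloxy)-4-methoxyphenyl]-5,8-dimethoxy-4H-chromen-4-one F9. BCl3 (1 equiv, CH2Cl2, −78 °C → 0 °C) then cleaves only the 5-OMe peri to the carbonyl through a six-membered boron chelate, giving 19. Stray loss of a benzyl group at this stage would be harmless, because step 12 removes them all.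

**Further compounds**
F1 | step 10 | 2-(benzyloxy)-1-(2,4,6-trihydroxyphenyl)ethan-1-one | O=C(COCc1ccccc1)c1c(O)cc(O)cc1O
F2 | step 10 | 3,5-bis(benzyloxy)-4-methoxybenzoic anhydride | COc1c(OCc2ccccc2)cc(C(=O)OC(=O)c2cc(OCc3ccccc3)c(OC)c(OCc3ccccc3)c2)cc1OCc1ccccc1
F3 | step 10 | 3-(benzyloxy)-2-[3,5-bis(benzyloxy)-4-methoxyphenyl]-5,7-dihydroxy-4H-chromen-4-one | COc1c(OCc2ccccc2)cc(-c2oc3cc(O)cc(O)c3c(=O)c2OCc2ccccc2)cc1OCc1ccccc1
F4 | step 10 | 3,7-bis(benzyloxy)-2-[3,5-bis(benzyloxy)-4-methoxyphenyl]-5-hydroxy-4H-chromen-4-one | COc1c(OCc2ccccc2)cc(-c2oc3cc(OCc4ccccc4)cc(O)c3c(=O)c2OCc2ccccc2)cc1OCc1ccccc1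
F5 | step 10 | potassium 3,7-bis(benzyloxy)-2-[3,5-bis(benzyloxy)-4-methoxyphenyl]-5-hydroxy-4-oxo-4H-chromen-8-yl sulfate | [K+].COc1c(OCc2ccccc2)cc(-c2oc3c(OS(=O)(=O)[O-])c(OCc4ccccc4)cc(O)c3c(=O)c2OCc2ccccc2)cc1OCc1ccccc1
F6 | step 9 | [3,5-bis(benzyloxy)-4-methoxyphenyl]methanol | COc1c(OCc2ccccc2)cc(CO)cc1OCc1ccccc1
F7 | step 9 | 3,5-bis(benzyloxy)-4-methoxybenzaldehyde | COc1c(OCc2ccccc2)cc(C=O)cc1OCc1ccccc1
F8 | step 9 | 2-(benzyloxy)-1-[4-(benzyloxy)-2,5-dimethoxyphenyl]-3-[3,5-bis(benzyloxy)-4-methoxyphenyl]-3-hydroxypropan-1-one (mixture of diastereomers) | COc1cc(C(=O)C(OCc2ccccc2)C(O)c2cc(OCc3ccccc3)c(OC)c(OCc3ccccc3)c2)c(OC)cc1OCc1ccccc1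
F9 | step 11 | 3,7-bis(benzyloxy)-2-[3,5-bis(benzyloxy)-4-methoxyphenyl]-5,8-dimethoxy-4H-chromen-4-one | COc1c(OCc2ccccc2)cc(-c2oc3c(OC)c(OCc4ccccc4)cc(OC)c3c(=O)c2OCc2ccccc2)cc1OCc1ccccc1
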